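**Retrosynthetic overview**
- The aryl ester between ring A and ring B is cut first: ring A acid 13 plus ring B phenol 21 (carboxyl held as a benzyl ester), joined with trifluoroacetic anhydride, then hydrogenolysis.
- The strategy rests on the salicylate pattern of ring A: C1 with its carboxyl carbon and the hydroxyl-bearing C2 are the three carbons of a malonate, the C4 methoxy group is a methyl enol ether already in place, C3 is an acetyl methyl group and C6 is the heptyl-bearing alkylidene carbon. The C2–C3 bond is disconnected.
- The open chain 10 comes from undec-3-yn-2-one (1-nonyne plus an acetyl donor), dibenzyl malonate and trimethyl orthoformate.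
- Ring B is not built: olivetol is formylated, its hydroxyls are differentiated (4-O-MOM, 2-O-methyl), and the aldehyde is oxidised and benzylated.
- Ring order: ring A is closed in step 4, ring B is carried from olivetol, and the two are joined in step 12.

Key step: step 4

Remark: ring A locants (C1 carboxyl-bearing, C2 hydroxyl, C3 H, C4 methoxyl, C5 H, C6 heptyl) are also used for the corresponding open-chain carbons. Compound 7 is expected as a mixture of C5=C6 isomers and keto/alkylidene tautomers (the E enone is drawn); all converge on 10, where C5–C6 is a single bond.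

**Step 1**
Reactants: 1 1-nonyne; 2 N-methoxy-N-methylacetamide
Product: 4 undec-3-yn-2-one, via 1-nonynyllithium 3 (not isolated)
Conditions: n-BuLi, THF, −78 °C; then 2, −78 → 0 °C; 1 M HCl
Reagents that add atoms: none
Why: Acylation of a lithium acetylide with a Weinreb amide should stop at the ketone, because the chelated tetrahedral adduct survives until the acidic quench.

**Step 2**
Reactants: 4 undec-3-yn-2-one; 5 dibenzyl malonate
Product: 7 dibenzyl 2-[(E)-1-heptyl-3-oxobut-1-enyl]malonate, via potassium dienolate 6 (not isolated)
Conditions: KOtBu (1.0 equiv), THF, −40 → 0 °C; cold AcOH quench; used crude without heating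
Reagents that add atoms: none
Why: Michael addition of the malonate anion to the ynone gives an allenolate that takes up the acidic malonate proton to become dienolate 6, and with a full equivalent of base the adduct stays anionic, a form in which lactonisation to the 2-pyranone would have to expel the much more basic benzyl oxide.

**Step 3**
Reactants: 7 dibenzyl 2-[(E)-1-heptyl-3-oxobut-1-enyl]malonate; 8 trimethyl orthoformate
Product: 10 dibenzyl 2-[(E)-1-heptyl-3-methoxybut-2-enylidene]malonate, via dimethyl ketal 9 (not isolated)
Conditions: HC(OMe)3, TsOH·H2O (cat.), CH2Cl2, rt → 40 °C; Et3N; chromatography on Et3N-treated silica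
Reagents that add atoms: none
Why: Acid-catalysed ketal exchange followed by 1,4-elimination of methanol through the acidic malonate C–H is the dienol ether formation known for conjugated enones, and it should give the push–pull diene with the methoxy group trans to C6, as in β-methoxy enoates.

**Step 4**
Reactants: 10 dibenzyl 2-[(E)-1-heptyl-3-methoxybut-2-enylidene]malonate
Product: 12 benzyl 2-heptyl-6-hydroxy-4-methoxybenzoate, via cyclohexadienone 11 (not isolated)
Conditions: KOtBu (2.5 equiv), THF–t-BuOH, 0 → 60 °C; then 1 M HCl
Reagents that add atoms: none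
Why: Proposed new method: tert-butoxide removes a proton from the C3 methyl group of 10, which is acidified through the enol ether and the alkylidene malonate, and gives a delocalised dienyl malonate anion whose C4–C5 bond has largely single-bond character, so that either enol ether geometry can place C3 beside an ester carbonyl. C3 then adds to that carbonyl carbon (C2) in a 6-(enolendo)-exo-trig Claisen (Dieckmann-type) closure, which can also be read as the disrotatory 6π closure of a 1-oxidotriene; benzyl oxide leaves to give dienone 11, whose C3–H is removed at once, and the resulting phenoxide of 12 makes the sequence irreversible. The closest known reaction types are the Michael–Dieckmann sequence in which a methyl ketone carbon closes onto a malonate ester to give dihydroresorcylates and the 6π closure of dienylketenes to phenols; new here is the remote deprotonation through a methyl enol ether and the attack of the anion on one of its own ester groups. Ring A is the only ring formed and no stereocentre is created. The selectivity needed is C3 against the heptyl α-CH2: the anion formed there is in equilibrium through t-BuOH and has no six-membered closure open to it, so it drains through the C3 anion, and since the two esters are identical the chain alone fixes hydroxyl at C2, methoxyl at C4 and heptyl at C6. A full excess of base keeps all of 10 anionic, so that the benzyl oxide set free cannot exchange the C4 methoxy group by addition–elimination, and the capped C4 oxygen rules out lactonisation to a 2-pyranone.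

**Step 5**
Reactants: 12 benzyl 2-heptyl-6-hydroxy-4-methoxybenzoate
Product: 13 2-heptyl-6-hydroxy-4-methoxybenzoic acid
Conditions: H2 (1 atm), 10% Pd/C, EtOAc, rt; used without heating
Reagents that add atoms: none
Why: Hydrogenolysis of the benzyl ester over palladium on carbon should free the acid without the basic hydrolysis that a 2,6-disubstituted benzoate resists.

**Step 6**
Reactants: 14 olivetol
Product: 16 2,4-dihydroxy-6-pentylbenzaldehyde, via aryl iminium chloride 15 (not isolated)
Conditions: POCl3, DMF, 0 °C → rt; then H2O, 50 °C
Reagents that add atoms: N,N-dimethylformamide, CN(C)C=O; water, O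
Why: Vilsmeier–Haack formylation of the resorcinol should occur para to one hydroxyl and ortho to the other, next to the pentyl chain, and not at the crowded carbon between the two hydroxyls.

**Step 7**
Reactants: 16 2,4-dihydroxy-6-pentylbenzaldehyde
Product: 17 2-hydroxy-4-(methoxymethoxy)-6-pentylbenzaldehyde
Conditions: MOMCl (1.1 equiv), K2CO3, acetone, 0 °C → rt
Reagents that add atoms: chloromethyl methyl ether, COCCl
Why: Williamson-type O-alkylation should be selective for the 4-hydroxyl, because the 2-hydroxyl is held in a hydrogen bond to the aldehyde and is less acidic and less nucleophilic.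

**Step 8**
Reactants: 17 2-hydroxy-4-(methoxymethoxy)-6-pentylbenzaldehyde
Product: 18 2-methoxy-4-(methoxymethoxy)-6-pentylbenzaldehyde
Conditions: MeI, K2CO3, DMF, 40 °C
Reagents that add atoms: iodomethane, CI
Why: With the 4-oxygen capped, Williamson methylation in DMF should alkylate the remaining hydrogen-bonded phenol, and the MOM acetal is stable to base.

**Step 9**
Reactants: 18 2-methoxy-4-(methoxymethoxy)-6-pentylbenzaldehyde
Product: 19 2-methoxy-4-(methoxymethoxy)-6-pentylbenzoic acid
Conditions: NaClO2, NaH2PO4, 2-methyl-2-butene, t-BuOH–H2O, rt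
Reagents that add atoms: sodium chlorite, [Na+].[O-]Cl=O
Why: Pinnick oxidation converts the aldehyde to the acid in a buffered medium that the MOM acetal tolerates, and 2-methyl-2-butene removes the hypochlorous acid that would chlorinate the electron-rich ring.

**Step 10**
Reactants: 19 2-methoxy-4-(methoxymethoxy)-6-pentylbenzoic acid
Product: 20 benzyl 2-methoxy-4-(methoxymethoxy)-6-pentylbenzoate
Conditions: BnBr, K2CO3, DMF, rt
Reagents that add atoms: benzyl bromide, BrCc1ccccc1
Why: The carboxylate of the hindered acid is alkylated at oxygen by benzyl bromide in an SN2 reaction, which does not need attack at the shielded carbonyl carbon.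

**Step 11**
Reactants: 20 benzyl 2-methoxy-4-(methoxymethoxy)-6-pentylbenzoate
Product: 21 benzyl 4-hydroxy-2-methoxy-6-pentylbenzoate
Conditions: conc. HCl (cat.), MeOH–THF, 40 °C
Reagents that add atoms: none
Why: Acid-catalysed acetal exchange transfers the methoxymethyl group to methanol, while the 2,6-disubstituted benzyl ester is too hindered for transesterification under these conditions.

**Step 12**
Reactants: 13 2-heptyl-6-hydroxy-4-methoxybenzoic acid; 21 benzyl 4-hydroxy-2-methoxy-6-pentylbenzoate
Product: 23 benzyl 4-[(2-heptyl-6-hydroxy-4-methoxybenzoyl)oxy]-2-methoxy-6-pentylbenzoate, via mixed anhydride 22 (not isolated)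
Conditions: (CF3CO)2O, toluene, 0 °C → rt; aq. NaHCO3 work-up
Reagents that add atoms: none
Why: Trifluoroacetic anhydride turns the 2,6-disubstituted acid into mixed anhydride 22, which acylates the free 4-hydroxyl of 21 in the standard depside esterification, while the hydroxyl of 13 is hydrogen-bonded to its own carbonyl and should not compete.

**Step 13**
Reactants: 23 benzyl 4-[(2-heptyl-6-hydroxy-4-methoxybenzoyl)oxy]-2-methoxy-6-pentylbenzoate
Product: 24 4-[(2-heptyl-6-hydroxy-4-methoxybenzoyl)oxy]-2-methoxy-6-pentylbenzoic acid (target)
Conditions: H2 (1 atm), 10% Pd/C, EtOAc, rt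
Reagents that add atoms: none
Why: Hydrogenolysis over palladium on carbon removes the benzyl ester and should leave the aryl ester link, the methyl ethers and the phenol untouched.

**Compound list**
1 | 1-nonyne | C#CCCCCCCC | starting material
2 | N-methoxy-N-methylacetamide | CC(=O)N(C)OC | starting material
3 | 1-nonynyllithium | [Li]C#CCCCCCCC | intermediate (not isolated)
4 | undec-3-yn-2-one | CCCCCCCC#CC(C)=O | intermediate
5 | dibenzyl malonate | O=C(CC(=O)OCc1ccccc1)OCc1ccccc1 | starting material
6 | potassium (E)-4-[bis(benzyloxycarbonyl)methylene]undec-2-en-2-olate (potassium dienolate of 7, one resonance form drawn) | CCCCCCCC(/C=C(\C)[O-])=C(C(=O)OCc1ccccc1)C(=O)OCc1ccccc1.[K+] | intermediate (not isolated)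
7 | dibenzyl 2-[(E)-1-heptyl-3-oxobut-1-enyl]malonate (E drawn; Z isomer and tautomers are carried on) | CCCCCCC/C(=C\C(C)=O)C(C(=O)OCc1ccccc1)C(=O)OCc1ccccc1 | intermediate
8 | trimethyl orthoformate | COC(OC)OC | starting material
9 | dibenzyl 2-[(E)-1-heptyl-3,3-dimethoxybut-1-enyl]malonate | CCCCCCC/C(=C\C(C)(OC)OC)C(C(=O)OCc1ccccc1)C(=O)OCc1ccccc1 | intermediate (not isolated)
10 | dibenzyl 2-[(E)-1-heptyl-3-methoxybut-2-enylidene]malonate (= dibenzyl 2-[(2E)-2-methoxyundec-2-en-4-ylidene]malonate) | CCCCCCCC(/C=C(\C)OC)=C(C(=O)OCc1ccccc1)C(=O)OCc1ccccc1 | intermediate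
11 | benzyl 2-heptyl-4-methoxy-6-oxocyclohexa-1,3-diene-1-carboxylate | CCCCCCCC1=C(C(=O)OCc2ccccc2)C(=O)CC(OC)=C1 | intermediate (not isolated)
12 | benzyl 2-heptyl-6-hydroxy-4-methoxybenzoate | CCCCCCCc1cc(OC)cc(O)c1C(=O)OCc1ccccc1 | intermediate
13 | 2-heptyl-6-hydroxy-4-methoxybenzoic acid | CCCCCCCc1cc(OC)cc(O)c1C(=O)O | intermediate
14 | olivetol (5-pentylbenzene-1,3-diol) | CCCCCc1cc(O)cc(O)c1 | starting material
15 | N-[(2,4-dihydroxy-6-pentylphenyl)methylidene]-N-methylmethanaminium chloride | CCCCCc1cc(O)cc(O)c1C=[N+](C)C.[Cl-] | intermediate (not isolated)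
16 | 2,4-dihydroxy-6-pentylbenzaldehyde | CCCCCc1cc(O)cc(O)c1C=O | intermediate
17 | 2-hydroxy-4-(methoxymethoxy)-6-pentylbenzaldehyde | CCCCCc1cc(OCOC)cc(O)c1C=O | intermediate
18 | 2-methoxy-4-(methoxymethoxy)-6-pentylbenzaldehyde | CCCCCc1cc(OCOC)cc(OC)c1C=O | intermediate
19 | 2-methoxy-4-(methoxymethoxy)-6-pentylbenzoic acid | CCCCCc1cc(OCOC)cc(OC)c1C(=O)O | intermediate
20 | benzyl 2-methoxy-4-(methoxymethoxy)-6-pentylbenzoate | CCCCCc1cc(OCOC)cc(OC)c1C(=O)OCc1ccccc1 | intermediate
21 | benzyl 4-hydroxy-2-methoxy-6-pentylbenzoate | CCCCCc1cc(O)cc(OC)c1C(=O)OCc1ccccc1 | intermediate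
22 | 2-heptyl-6-hydroxy-4-methoxybenzoic trifluoroacetic anhydride | CCCCCCCc1cc(OC)cc(O)c1C(=O)OC(=O)C(F)(F)F | intermediate (not isolated)
23 | benzyl 4-[(2-heptyl-6-hydroxy-4-methoxybenzoyl)oxy]-2-methoxy-6-pentylbenzoate | CCCCCCCc1cc(OC)cc(O)c1C(=O)Oc1cc(CCCCC)c(C(=O)OCc2ccccc2)c(OC)c1 | intermediate
24 | 4-[(2-heptyl-6-hydroxy-4-methoxybenzoyl)oxy]-2-methoxy-6-pentylbenzoic acid | CCCCCCCc1cc(OC)cc(O)c1C(=O)Oc1cc(CCCCC)c(C(=O)O)c(OC)c1 | target

**Step count**
Total: 13 steps. Longest linear sequence: 8 steps (olivetol 14 to target 24, steps 6–11, 12, 13); the ring A branch is 7 steps (steps 1–5, 12, 13).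

**Steps most likely to fail**

Step 4 (the step proposed as new). The dienyl malonate anion of 10 is strongly stabilised and may add to its own ester too slowly. It could also be held as the heptyl-side anion without returning, or the enol ether could be lost by hydrolysis or by methoxy exchange. The fallback uses known chemistry, sets out from dibenzyl malonate 5 and returns at 12. Wittig reaction of octanal with 1-(triphenylphosphoranylidene)propan-2-one gives (E)-undec-3-en-2-one F1. KOtBu in refluxing THF adds 5 to F1 to give dibenzyl 2-(1-heptyl-3-oxobutyl)malonate F2. In the same flask the methyl ketone carbon of F2 closes onto a malonate ester (Dieckmann), giving benzyl 6-heptyl-2-hydroxy-4-oxocyclohex-2-ene-1-carboxylate F3, the classical alkylresorcylate ring synthesis. Bromine in DMF (bromination, then loss of HBr on warming) aromatises F3 to benzyl 2-heptyl-4,6-dihydroxybenzoate F4. One equivalent of MeI with K2CO3 in acetone methylates only the 4-hydroxyl, the 2-hydroxyl being hydrogen-bonded to the ester, and gives 12.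

Step 2. The Z-configured share of the adduct may lactonise to the 2-pyranone with loss of benzyl alcohol during quench or isolation, and the ynone may take up a second nucleophile or isomerise at its propargylic CH2 under base. The fallback sets out from 4 and 5 and returns at 10, bypassing 7 and step 3. Dienolate 6 is formed as in step 2 and is not protonated. It is treated in the same flask at −78 °C with methyl trifluoromethanesulfonate in THF–DMPU, where a hard methylating agent should alkylate the ketone oxygen of the ambident anion and give 10 directly. Competing C-methylation at the hindered malonate carbon is the point to watch. No new compound is made (F0).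

Step 3. Ketal 9 may not lose methanol cleanly, the acid may lactonise 7 or exchange benzyl for methyl esters, and 10 may hydrolyse back to 7 on silica. The fallback sets out from 7 and returns at 12. Soft enolisation with TIPSOTf and Et3N in CH2Cl2 at 0 °C silylates the ketone oxygen without acid and gives dibenzyl 2-[(E)-1-heptyl-3-(triisopropylsilyloxy)but-2-enylidene]malonate F5. F5 is cyclised under the conditions of step 4 to benzyl 2-heptyl-6-hydroxy-4-(triisopropylsilyloxy)benzoate F6. CsF and one equivalent of MeI in DMF at rt then exchange silicon for methyl at the 4-oxygen in one pot, the hydrogen-bonded 2-hydroxyl reacting more slowly, to give 12.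

**Further compounds**
F1 | step 4 | (E)-undec-3-en-2-one | CCCCCCC/C=C/C(C)=O
F2 | step 4 | dibenzyl 2-(1-heptyl-3-oxobutyl)malonate (racemic) | CCCCCCCC(CC(C)=O)C(C(=O)OCc1ccccc1)C(=O)OCc1ccccc1
F3 | step 4 | benzyl 6-heptyl-2-hydroxy-4-oxocyclohex-2-ene-1-carboxylate (racemic, trans drawn; both centres are lost on aromatisation) | CCCCCCC[C@@H]1CC(=O)C=C(O)[C@H]1C(=O)OCc1ccccc1
F4 | step 4 | benzyl 2-heptyl-4,6-dihydroxybenzoate | CCCCCCCc1cc(O)cc(O)c1C(=O)OCc1ccccc1
F0 | step 2 | none | none
F5 | step 3 | dibenzyl 2-[(E)-1-heptyl-3-(triisopropylsilyloxy)but-2-enylidene]malonate | CCCCCCCC(/C=C(\C)O[Si](C(C)C)(C(C)C)C(C)C)=C(C(=O)OCc1ccccc1)C(=O)OCc1ccccc1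
F6 | step 3 | benzyl 2-heptyl-6-hydroxy-4-(triisopropylsilyloxy)benzoate | CCCCCCCc1cc(O[Si](C(C)C)(C(C)C)C(C)C)cc(O)c1C(=O)OCc1ccccc1
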